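The rate constants are assumed; the run is a simulation.

The easy step came first: I asked what one steady level of dissolved starting material did to the catalyst.

    starting material + free catalyst → catalyst intermediate (k1 = 4.5 M⁻¹ s⁻¹)
    catalyst intermediate → free catalyst + target (k2 = 0.57 s⁻¹)
    solid substrate ⇌ starting material, rate k3*(cs3 - [starting material]) while solid is left; crystals form when [starting material] > cs3 (cs3 = 0.94 M, k3 = 0.20 s⁻¹)

solid substrate 2.0 M; free catalyst 12 mol%

- the form that holds most of the catalyst when 20 % of the solid substrate are converted (what has only dissolved counts as not reacted) (catalyst intermediate / free catalyst)
- its share of the catalyst then

Let A be the concentration of starting material. When binding and release balance, the intermediate's share is A/(A+K), where K is the release constant over the binding constant, 0.127 M, the Michaelis constant. I assumed this balance throughout, although it is approached gradually: at A = K the gap to it shrinks with a time constant of 0.877 s.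

The mark meant 0.400 M converted, as target plus intermediate, on a catalyst charge of 0.240 M. I replaced the rising curve of A by a mean, 0.5 of its end value. Each row tries one end value of A. The time is what release at the mean share needs to make the target part of the mark, and the amount required is end A plus the mark.

- First trial: end A 0.127 M, end share 50.0 %, mean share 33.3 %, time to the mark 6.14 s, solid dissolved in that time 1.08 M, amount required 0.527 M.
- Second trial: end A 0.253 M, end share 66.7 %, mean share 50.0 %, time to the mark 3.51 s, solid dissolved in that time 0.571 M, amount required 0.653 M.

In the first row the solid supplied more than was required, so A had to end higher. In the second it fell short, but narrowly. A straight line between the two gaps put the end of A at 0.237 M, so I committed to catalyst intermediate as resting state, at 65.2 %. I had tested neither the mean nor the assumed balance, so this figure remained an estimate.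

The forecast said catalyst intermediate at 69 %, above my figure, on the ground that “Binding is fast relative to turnover”.

The flask gave catalyst intermediate at 65.7 %, reaching the mark at 4.35 s while making target at 0.0899 M s⁻¹. I then put K to work later in the same flask. At 15.0 s the starting material stood at 20.2 % of the charge, which is 0.404 M, so A/(A+K) gave 76.1 %, and the catalyst intermediate held 76.1 %.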